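## The problem

The target is a depside: two fully substituted benzene rings joined by one aryl ester. Ring A is the methyl benzoate ring (C1 CO2CH3, C2 OH, C3 CH3, C4 O-acyl, C5 CH3, C6 CH3). Ring B is the chlorinated salicyloyl ring (C1' carboxyl, C2' OH, C3' CH3, C4' OCH3, C5' Cl, C6' CH3). There is no stereocentre, so the difficulty is regiochemistry on two hexasubstituted rings and the formation of one very hindered bond. The ester oxygen O4 sits between the C3 and C5 methyl groups. The acyl carbon sits between the C2' oxygen and the C6' methyl group. Acyl substitution therefore has to bring a doubly ortho-substituted phenol to a doubly ortho-substituted carbonyl. The finished depside ester is an active aryl ester and will not tolerate hydroxide or alkoxide. The aryl chloride is at risk under hydrogenolysis. The C4' methyl ether must survive whatever releases the two chelated phenols, and those phenols are easily oxidised. The enabling feature is C4 of ring A: it is para to the ester, flanked by two methyl groups and has no ortho hydrogen. As a ligand on trivalent iodine, ring A is then the electron-poorer and more congested of two aryl groups, which is the one handed to an oxygen nucleophile. The C4–O4 bond can therefore be made by arylating the ring B carboxylate.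

## Retrosynthesis

**Target 18 to bis-benzyl ether 17.** The two O–H bonds of the salicylate hydroxyls are masked as benzyl ethers. Free phenols would be arylated by the iodonium salt and oxidised by the peracid used to make it. Methyl ethers would have to be told apart from the C4' methoxy group at the end. Silyl ethers would not survive the hot hydroxide used on ring B. The forward step must remove two benzyl groups without hydrogen gas (C5'–Cl) and without a nucleophile (depside ester); a boron Lewis acid with an arene cation trap at low temperature fits.

**17 to iodonium salt 9 and acid 14.** The C4–O4 aryl–oxygen bond is cut, not the neighbouring acyl–oxygen bond. Cutting the acyl–oxygen bond would require a ring A phenol between two methyl groups to attack a 2,6-disubstituted aroyl derivative. Cutting C4–O4 moves bond formation to the ring A carbon. There, the two ortho methyl groups accelerate ligand coupling at iodine, and the hindrance of the acid counts for little because its oxygen is the nucleophile. The cut divides the molecule into halves of similar size, and ring A no longer needs an oxygen at C4. The forward reaction must transfer ring A and not the auxiliary aryl group, and must tolerate ortho substitution on both partners.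

**9 to iodide 6 and arene 7.** The bond between iodine and the trimethoxyphenyl ring is cut. Oxidation of 6 to trivalent iodine and substitution on 7 rebuild it in one flask. The 2,4,6-trimethoxyphenyl group is chosen as auxiliary over phenyl or mesityl. It is the most electron-rich, has no hydrogen ortho to iodine, and comes from a cheap arene.

**6 to phenol 5 to ester 4.** The O–benzyl bond and the C4–I bond are cut in that order. Iodination is placed on the free phenol 4 so that no benzyl ring competes for the electrophile. It is placed on the ester and not on the acid so that ipso attack with loss of CO2 cannot occur. C4 is the only ring carbon of 4 that carries hydrogen. The forward step must overcome the deactivation by the para ester.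

**4 to acid 3 to aldehyde 2 to phenol 1.** The O–CH3 bond of the ester, the oxidation state of C1's carbon substituent, and the ring C1–CHO bond are removed in turn. Phenol 1 has one free ortho position and a blocked para position. A chelation-controlled ortho-formylation therefore gives the pattern of ring A without isomers.

**14 to ester 13 to phenol 12 to 11 to methyl atrarate 10.** The acid is unmasked from its methyl ester. Before that, the O2'–benzyl bond, the C5'–Cl bond and the O4'–CH3 bond are cut. Compound 10 already holds every carbon of ring B. The non-chelated 4-hydroxyl is methylated first. The one remaining ring hydrogen, para to the hydroxyl and ortho to the methoxy group, is then replaced by chlorine. The chelated hydroxyl is benzylated last. The only demanding forward step is hydrolysis of the 2,6-disubstituted ester.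

## Roads not taken

**Alternative 1:** Ring A would be built from acyclic pieces by cutting C1–C6 and C2–C3. A malonic ester adds to the β-carbon of an acyclic α-methyl enone and the ethyl ketone enolate closes onto a malonate carbonyl. This gives methyl 3,5,6-trimethyl-2,4-dioxocyclohexane-1-carboxylate A1. Dehydrogenation gives methyl 2,4-dihydroxy-3,5,6-trimethylbenzoate A2, whose non-chelated 4-hydroxyl is then acylated with a ring B acid such as 14.
- Merits: cheap reagents, two ring bonds in one flask, all six substituents fixed by construction, both oxygens present from the start.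
- Where it is better: it reaches a ring A building block in two steps, against five for iodide 6, and needs no substitution at a deactivated ring position.
- Weak points: a fully substituted dihydroresorcinol must be aromatised with a stoichiometric oxidant. The route also ends with the acylation of a di-ortho-methyl phenol by a di-ortho-substituted acid, the slow step of depside synthesis.
- What the chosen plan sets against it: the joining step is moved to an aryl carbon where ortho substitution helps, at the price of more steps on ring A and the use of hypervalent iodine.

**Alternative 2:** Ring A would be formed by a Danheiser benzannulation, cutting C3–C4, C1–C2 and C4–C5. Photochemical Wolff rearrangement of a 2-diazo-3-oxo-4-enoate gives a vinylketene. Addition of a silyloxypropyne, four-electron ring opening and six-electron closure give methyl 4-hydroxy-3,5,6-trimethyl-2-(triisopropylsilyloxy)benzoate A3.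
- Merits: the hexasubstituted ring arrives in one operation, with regiochemistry set by the polarity of the ynol ether.
- Where it is better: the two oxygens are already differentiated, O4 free and O2 silylated. The chosen plan obtains that differentiation only because O4 comes with the acid.
- Weak points: the diazo keto ester and the silyl ynol ether each need separate preparation. The ketene is tetrasubstituted and its cycloaddition is sterically slow. The photochemical step limits scale. A3 still has to be acylated at its hindered 4-hydroxyl, and the silyl group must later be removed beside a depside ester.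
- What the chosen plan sets against it: a commodity phenol, standard reactions throughout, and no hindered acylation.

**Alternative 3:** Ring B would be built on a ring A ester by cutting C1'–C2' and C5'–C6'. Phenol A2 is acylated at O4 with a but-2-ynoyl group to give methyl 4-(but-2-ynoyloxy)-2-hydroxy-3,5,6-trimethylbenzoate A5. A Brassard-type 1,3-dimethoxy-1-silyloxy diene carrying the future C3' methyl adds to the triple bond. Acidic work-up aromatises to the target without chlorine, methyl 2-hydroxy-4-[(2-hydroxy-4-methoxy-3,6-dimethylbenzoyl)oxy]-3,5,6-trimethylbenzoate A4. Chlorination at C5', the only aromatic C–H of A4, would finish the synthesis.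
- Merits: the late chlorination is unambiguous in position.
- Where it is better: the ester bond is made with a slim, linear acyl group, so the hindered-on-hindered coupling disappears altogether.
- Weak points: A5 is an internal, β-methylated alkynoate and a sluggish dienophile. The tetrasubstituted ketene acetal diene is sensitive and can be acylated by the aryl ester or protonated by the free phenol. The route is linear on ring A and still needs A2. Chlorinating a molecule with two free, electron-rich phenols invites ipso attack.
- What the chosen plan sets against it: ring B comes from a commercial, fully substituted benzoate in four standard steps, and the synthesis stays convergent.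

Key step: step 11

Assumption: 2,4,5-trimethylphenol, 1,3,5-trimethoxybenzene and methyl 2,4-dihydroxy-3,6-dimethylbenzoate are taken as purchasable; the target has no stereocentre, so no configuration has to be set or preserved.

## Route

Step 1
Reactants: 1 2,4,5-trimethylphenol
Product: 2 2-hydroxy-3,5,6-trimethylbenzaldehyde
Conditions: MgCl2, Et3N, (CH2O)n, MeCN, reflux; aq. HCl work-up
Reagents that add atoms: paraformaldehyde (as formaldehyde), C=O
Why: Magnesium-mediated ortho-formylation of a phenol (Casnati–Skattebøl reaction): the magnesium phenoxide delivers formaldehyde to the only free ortho carbon and a second formaldehyde accepts hydride from the hydroxymethyl intermediate; the para position is blocked by methyl, so one isomer is expected.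

Step 2
Reactants: 2 2-hydroxy-3,5,6-trimethylbenzaldehyde
Product: 3 2-hydroxy-3,5,6-trimethylbenzoic acid
Conditions: NaClO2, NaH2PO4, 2-methyl-2-butene, t-BuOH/H2O, rt
Reagents that add atoms: sodium chlorite, [Na+].[O-]Cl=O
Why: Pinnick oxidation of an aldehyde to the acid; the alkene traps the hypochlorous acid formed, so the ring and the phenol should not be chlorinated or oxidised.

Step 3
Reactants: 3 2-hydroxy-3,5,6-trimethylbenzoic acid
Product: 4 methyl 2-hydroxy-3,5,6-trimethylbenzoate
Conditions: MeI, KHCO3, DMF, 40 °C
Reagents that add atoms: iodomethane, CI
Why: Carboxylate alkylation by SN2 at the methyl carbon, which is indifferent to the crowding around the carbonyl; hydrogen carbonate is too weak a base to ionise the chelated phenol, so only the ester should form.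

Step 4
Reactants: 4 methyl 2-hydroxy-3,5,6-trimethylbenzoate
Product: 5 methyl 2-hydroxy-4-iodo-3,5,6-trimethylbenzoate
Conditions: NIS, TfOH (cat.), CF3CO2H/CH2Cl2, 0 °C to rt
Reagents that add atoms: N-iodosuccinimide, O=C1CCC(=O)N1I
Why: Electrophilic aromatic iodination with acid-activated N-iodosuccinimide; C4 is the only ring carbon bearing hydrogen and its two ortho methyl groups offset the para ester, while ipso adducts at methyl-bearing carbons can only revert; the ester (not the acid) is used so that iodine cannot displace CO2.

Step 5
Reactants: 5 methyl 2-hydroxy-4-iodo-3,5,6-trimethylbenzoate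
Product: 6 methyl 2-(benzyloxy)-4-iodo-3,5,6-trimethylbenzoate
Conditions: BnBr, K2CO3, DMF, 60 °C
Reagents that add atoms: benzyl bromide, BrCc1ccccc1
Why: Williamson ether synthesis; warm carbonate in a dipolar solvent breaks the hydrogen bond to the ester and the phenoxide is benzylated despite its two ortho neighbours.

Step 6
Reactants: 6 methyl 2-(benzyloxy)-4-iodo-3,5,6-trimethylbenzoate; 7 1,3,5-trimethoxybenzene
Product: 9 [3-(benzyloxy)-4-(methoxycarbonyl)-2,5,6-trimethylphenyl](2,4,6-trimethoxyphenyl)iodonium 4-methylbenzenesulfonate, via hydroxy(tosyloxy)iodoarene 8 (not isolated)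
Conditions: mCPBA, TsOH·H2O, MeCN, 77 °C; then 7, 77 °C to rt
Reagents that add atoms: p-toluenesulfonic acid monohydrate, Cc1ccc(cc1)S(=O)(=O)O.O
Why: One-pot diaryliodonium synthesis: the peracid oxidises the aryl iodide to trivalent iodine, the sulfonic acid gives the Koser-type reagent 8, and this electrophile substitutes the very electron-rich arene 7 at carbon with loss of water; ring A has no free position and the benzyl ring is far less nucleophilic than 7, so one salt is expected.

Step 7
Reactants: 10 methyl 2,4-dihydroxy-3,6-dimethylbenzoate (methyl atrarate)
Product: 11 methyl 2-hydroxy-4-methoxy-3,6-dimethylbenzoate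
Conditions: MeI (1.1 equiv), K2CO3, acetone, reflux
Reagents that add atoms: iodomethane, CI
Why: Selective Williamson methylation; the 2-hydroxyl is tied up in a hydrogen bond to the ester and is both less acidic and less nucleophilic, so the 4-hydroxyl reacts first.

Step 8
Reactants: 11 methyl 2-hydroxy-4-methoxy-3,6-dimethylbenzoate
Product: 12 methyl 5-chloro-2-hydroxy-4-methoxy-3,6-dimethylbenzoate
Conditions: SO2Cl2, CH2Cl2, 0 °C to rt
Reagents that add atoms: sulfuryl chloride, O=S(=O)(Cl)Cl
Why: Electrophilic aromatic chlorination at the single free ring position, which is para to the hydroxyl and ortho to the methoxy group; one equivalent in the dark keeps the reaction ionic and away from the benzylic methyl groups.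

Step 9
Reactants: 12 methyl 5-chloro-2-hydroxy-4-methoxy-3,6-dimethylbenzoate
Product: 13 methyl 2-(benzyloxy)-5-chloro-4-methoxy-3,6-dimethylbenzoate
Conditions: BnBr, K2CO3, DMF, 60 °C
Reagents that add atoms: benzyl bromide, BrCc1ccccc1
Why: Williamson ether synthesis on the chelated phenol, as in step 5.

Step 10
Reactants: 13 methyl 2-(benzyloxy)-5-chloro-4-methoxy-3,6-dimethylbenzoate
Product: 14 2-(benzyloxy)-5-chloro-4-methoxy-3,6-dimethylbenzoic acid
Conditions: KOH, DMSO/H2O, 90 °C; then aq. HCl
Reagents that add atoms: potassium hydroxide, [K+].[OH-]
Why: Saponification of a 2,6-disubstituted benzoate with poorly solvated hydroxide in aqueous DMSO, the usual answer to hindered methyl esters; the benzyl ether, the methyl ether and the unactivated aryl chloride are inert to hydroxide.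

Step 11
Reactants: 14 2-(benzyloxy)-5-chloro-4-methoxy-3,6-dimethylbenzoic acid; 9 [3-(benzyloxy)-4-(methoxycarbonyl)-2,5,6-trimethylphenyl](2,4,6-trimethoxyphenyl)iodonium 4-methylbenzenesulfonate
Product: 17 methyl 2-(benzyloxy)-4-{[2-(benzyloxy)-5-chloro-4-methoxy-3,6-dimethylbenzoyl]oxy}-3,5,6-trimethylbenzoate, via potassium carboxylate 15 (not isolated), via aryl(carboxylato)iodane 16 (not isolated)
Conditions: KOtBu, toluene, rt; then 9, 110 °C
Reagents that add atoms: none
Why: This is the metal-free O-arylation of a carboxylate by a diaryliodonium salt, a known reaction type applied here to two partners that are both substituted at both ortho positions. Carboxylate 15 displaces tosylate on trivalent iodine to give the T-shaped iodane 16, and reductive ligand coupling joins the carboxylate oxygen to the ipso carbon C4 of ring A while 2-iodo-1,3,5-trimethoxybenzene departs with iodine in the monovalent state. No ring is closed and no stereocentre is formed. The selectivity needed is transfer of the ring A aryl group and not of the trimethoxyphenyl group. Ring A carries the ester para to iodine and is the electron-poorer ligand, its two ortho methyl groups add the ortho acceleration of ligand coupling, and three methoxy groups make the ipso carbon of the auxiliary a poor acceptor. Neither aryl group has a hydrogen ortho to iodine, so an aryne pathway and its scrambling are excluded. The new bond forms at an aryl carbon and not at the shielded acyl carbon, so the 2,6-disubstitution of the acid costs little. The tert-butoxide is consumed before 9 is added, so no alkoxide is present to attack the methyl ester or the new aryl ester.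

Step 12
Reactants: 17 methyl 2-(benzyloxy)-4-{[2-(benzyloxy)-5-chloro-4-methoxy-3,6-dimethylbenzoyl]oxy}-3,5,6-trimethylbenzoate
Product: 18 methyl 4-[(5-chloro-2-hydroxy-4-methoxy-3,6-dimethylbenzoyl)oxy]-2-hydroxy-3,5,6-trimethylbenzoate
Conditions: BCl3, C6HMe5, CH2Cl2, −78 °C; aqueous work-up
Reagents that add atoms: none
Why: Lewis-acid debenzylation of aryl benzyl ethers with pentamethylbenzene as a non-basic benzyl cation trap; both benzyloxy groups are ortho to a carbonyl that chelates boron, so they should cleave at −78 °C, where the C4' methyl ether, the aryl chloride and both esters are left alone.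

## Compound list

1 | 2,4,5-trimethylphenol | Cc1cc(C)c(C)cc1O | starting material
2 | 2-hydroxy-3,5,6-trimethylbenzaldehyde | O=Cc1c(C)c(C)cc(C)c1O | intermediate
3 | 2-hydroxy-3,5,6-trimethylbenzoic acid | OC(=O)c1c(C)c(C)cc(C)c1O | intermediate
4 | methyl 2-hydroxy-3,5,6-trimethylbenzoate | COC(=O)c1c(C)c(C)cc(C)c1O | intermediate
5 | methyl 2-hydroxy-4-iodo-3,5,6-trimethylbenzoate | COC(=O)c1c(C)c(C)c(I)c(C)c1O | intermediate
6 | methyl 2-(benzyloxy)-4-iodo-3,5,6-trimethylbenzoate | COC(=O)c1c(C)c(C)c(I)c(C)c1OCc1ccccc1 | intermediate
7 | 1,3,5-trimethoxybenzene | COc1cc(OC)cc(OC)c1 | starting material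
8 | methyl 2-(benzyloxy)-4-[hydroxy(tosyloxy)iodo]-3,5,6-trimethylbenzoate (not isolated) | COC(=O)c1c(C)c(C)c(I(O)OS(=O)(=O)c2ccc(C)cc2)c(C)c1OCc1ccccc1 | intermediate
9 | [3-(benzyloxy)-4-(methoxycarbonyl)-2,5,6-trimethylphenyl](2,4,6-trimethoxyphenyl)iodonium 4-methylbenzenesulfonate | COC(=O)c1c(C)c(C)c([I+]c2c(OC)cc(OC)cc2OC)c(C)c1OCc1ccccc1.Cc1ccc(cc1)S(=O)(=O)[O-] | intermediate
10 | methyl 2,4-dihydroxy-3,6-dimethylbenzoate (methyl atrarate) | COC(=O)c1c(C)cc(O)c(C)c1O | starting material
11 | methyl 2-hydroxy-4-methoxy-3,6-dimethylbenzoate | COC(=O)c1c(C)cc(OC)c(C)c1O | intermediate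
12 | methyl 5-chloro-2-hydroxy-4-methoxy-3,6-dimethylbenzoate | COC(=O)c1c(C)c(Cl)c(OC)c(C)c1O | intermediate
13 | methyl 2-(benzyloxy)-5-chloro-4-methoxy-3,6-dimethylbenzoate | COC(=O)c1c(C)c(Cl)c(OC)c(C)c1OCc1ccccc1 | intermediate
14 | 2-(benzyloxy)-5-chloro-4-methoxy-3,6-dimethylbenzoic acid | OC(=O)c1c(C)c(Cl)c(OC)c(C)c1OCc1ccccc1 | intermediate
15 | potassium 2-(benzyloxy)-5-chloro-4-methoxy-3,6-dimethylbenzoate (not isolated) | [K+].[O-]C(=O)c1c(C)c(Cl)c(OC)c(C)c1OCc1ccccc1 | intermediate
16 | [2-(benzyloxy)-5-chloro-4-methoxy-3,6-dimethylbenzoato][3-(benzyloxy)-4-(methoxycarbonyl)-2,5,6-trimethylphenyl](2,4,6-trimethoxyphenyl)iodine, T-shaped trivalent iodane (not isolated) | COC(=O)c1c(C)c(C)c(I(OC(=O)c2c(C)c(Cl)c(OC)c(C)c2OCc2ccccc2)c2c(OC)cc(OC)cc2OC)c(C)c1OCc1ccccc1 | intermediate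
17 | methyl 2-(benzyloxy)-4-{[2-(benzyloxy)-5-chloro-4-methoxy-3,6-dimethylbenzoyl]oxy}-3,5,6-trimethylbenzoate | COC(=O)c1c(C)c(C)c(OC(=O)c2c(C)c(Cl)c(OC)c(C)c2OCc2ccccc2)c(C)c1OCc1ccccc1 | intermediate
18 | methyl 4-[(5-chloro-2-hydroxy-4-methoxy-3,6-dimethylbenzoyl)oxy]-2-hydroxy-3,5,6-trimethylbenzoate | COC(=O)c1c(C)c(C)c(OC(=O)c2c(C)c(Cl)c(OC)c(C)c2O)c(C)c1O | target

## Step count and risks

Total: 12 steps. Longest linear sequence: 8 steps (steps 1 to 6, then 11 and 12, from 1 to 18). The ring B branch (steps 7 to 10) joins at step 11.

**Step 11 (key step).** The carboxylate may be delivered to the wrong aryl ligand, giving the trimethoxyphenyl ester and returning iodide 6. Ligand coupling may also be so slow, with four ortho substituents around the new bond, that homolytic decomposition of the iodane takes over. The fallback gives up the aryl–oxygen disconnection and makes the acyl–oxygen bond classically; it sets out from 6 and 14 and returns at 17.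
- Iodine–magnesium exchange on 6 (iPrMgCl·LiCl, THF, −20 °C) and trapping with 2-isopropoxy-4,4,5,5-tetramethyl-1,3,2-dioxaborolane would give methyl 2-(benzyloxy)-3,5,6-trimethyl-4-(4,4,5,5-tetramethyl-1,3,2-dioxaborolan-2-yl)benzoate F1.
- Oxidation with buffered hydrogen peroxide at 0 °C would give methyl 2-(benzyloxy)-4-hydroxy-3,5,6-trimethylbenzoate F2.
- Acid 14 with oxalyl chloride and catalytic DMF would give 2-(benzyloxy)-5-chloro-4-methoxy-3,6-dimethylbenzoyl chloride F3.
- The sodium phenoxide of F2 (NaH, THF) would be acylated by F3 to give 17. This is slow but known chemistry for 2,6-disubstituted aroyl chlorides.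

**Step 4.** Substitution at C4 may be too slow, because the position is meta to the hydroxyl and para to the ester. Reversible ipso attack at the methyl-bearing carbons and oxidation of the phenol may then consume the reagent. The fallback installs iodine before the ester exists; it sets out from 1 and returns at 6.
- Double iodination of 1 (NIS, CF3CO2H) should give 3,6-diiodo-2,4,5-trimethylphenol F4. The second iodine enters a position that is para to iodine, not to an ester.
- Benzylation gives 1-(benzyloxy)-3,6-diiodo-2,4,5-trimethylbenzene F5.
- Iodine–magnesium exchange (iPrMgCl·LiCl, THF, −40 °C) is expected to be faster at the iodine next to the benzyloxy group, which is inductively activated and can chelate magnesium. Quenching with methyl chloroformate would give 6.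

**Step 6.** Oxidation of the hindered, electron-poor iodide may stall, or the hot peracid and sulfonic acid may degrade the benzyl ether before the iodonium salt forms. The fallback reverses the roles, with a nucleophilic ring A and a bought trivalent iodine reagent; it sets out from 6 and returns at 17.
- Iodine–magnesium exchange on 6, triisopropyl borate and acidic work-up would give [3-(benzyloxy)-4-(methoxycarbonyl)-2,5,6-trimethylphenyl]boronic acid F6.
- F6 with [hydroxy(tosyloxy)iodo]benzene in CH2Cl2 would give [3-(benzyloxy)-4-(methoxycarbonyl)-2,5,6-trimethylphenyl](phenyl)iodonium 4-methylbenzenesulfonate F7 by boron-to-iodine exchange.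
- F7 would replace 9 under the conditions of step 11 and give 17. Phenyl is a weaker bystander than trimethoxyphenyl, so selectivity would then rest on the ortho methyl groups and the para ester of ring A.

**Step 10.** Hydroxide attack at the shielded carbonyl may be incomplete even at 90 °C, and longer heating invites decomposition. The fallback avoids acyl substitution by a redox detour; it sets out from 13 and returns at 14.
- Reduction with LiAlH4 (THF, 0 °C) would give [2-(benzyloxy)-5-chloro-4-methoxy-3,6-dimethylphenyl]methanol F8.
- Oxidation with MnO2 would give 2-(benzyloxy)-5-chloro-4-methoxy-3,6-dimethylbenzaldehyde F9.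
- Pinnick oxidation as in step 2 would give 14.

**Step 12.** Cleavage of two crowded benzyl ethers may be incomplete at −78 °C. On warming, loss of the twisted C4' methyl ether or of the depside ester may begin. The fallback is reductive instead of Lewis-acidic: hydrogenolysis of 17 (H2, Pd/C, EtOAc, rt) directly to 18, stopped as soon as both benzyl groups are gone. The chlorine lies between a methyl and a methoxy group and should be reduced more slowly than the benzyl ethers. No new compound is involved.

## Further compounds

F1 | step 11 | methyl 2-(benzyloxy)-3,5,6-trimethyl-4-(4,4,5,5-tetramethyl-1,3,2-dioxaborolan-2-yl)benzoate | COC(=O)c1c(C)c(C)c(B2OC(C)(C)C(C)(C)O2)c(C)c1OCc1ccccc1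
F2 | step 11 | methyl 2-(benzyloxy)-4-hydroxy-3,5,6-trimethylbenzoate | COC(=O)c1c(C)c(C)c(O)c(C)c1OCc1ccccc1
F3 | step 11 | 2-(benzyloxy)-5-chloro-4-methoxy-3,6-dimethylbenzoyl chloride | O=C(Cl)c1c(C)c(Cl)c(OC)c(C)c1OCc1ccccc1
F4 | step 4 | 3,6-diiodo-2,4,5-trimethylphenol | Cc1c(I)c(C)c(C)c(I)c1O
F5 | step 4 | 1-(benzyloxy)-3,6-diiodo-2,4,5-trimethylbenzene | Cc1c(I)c(C)c(C)c(I)c1OCc1ccccc1
F6 | step 6 | [3-(benzyloxy)-4-(methoxycarbonyl)-2,5,6-trimethylphenyl]boronic acid | COC(=O)c1c(C)c(C)c(B(O)O)c(C)c1OCc1ccccc1
F7 | step 6 | [3-(benzyloxy)-4-(methoxycarbonyl)-2,5,6-trimethylphenyl](phenyl)iodonium 4-methylbenzenesulfonate | COC(=O)c1c(C)c(C)c([I+]c2ccccc2)c(C)c1OCc1ccccc1.Cc1ccc(cc1)S(=O)(=O)[O-]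
F8 | step 10 | [2-(benzyloxy)-5-chloro-4-methoxy-3,6-dimethylphenyl]methanol | OCc1c(C)c(Cl)c(OC)c(C)c1OCc1ccccc1
F9 | step 10 | 2-(benzyloxy)-5-chloro-4-methoxy-3,6-dimethylbenzaldehyde | O=Cc1c(C)c(Cl)c(OC)c(C)c1OCc1ccccc1
F0 | step 12 | none | none
A1 | alternative 1 | methyl 3,5,6-trimethyl-2,4-dioxocyclohexane-1-carboxylate (mixture of diastereomers and enol forms) | COC(=O)C1C(C)C(C)C(=O)C(C)C1=O
A2 | alternative 1 | methyl 2,4-dihydroxy-3,5,6-trimethylbenzoate | COC(=O)c1c(C)c(C)c(O)c(C)c1O
A3 | alternative 2 | methyl 4-hydroxy-3,5,6-trimethyl-2-(triisopropylsilyloxy)benzoate | COC(=O)c1c(C)c(C)c(O)c(C)c1O[Si](C(C)C)(C(C)C)C(C)C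
A4 | alternative 3 | methyl 2-hydroxy-4-[(2-hydroxy-4-methoxy-3,6-dimethylbenzoyl)oxy]-3,5,6-trimethylbenzoate | COC(=O)c1c(C)c(C)c(OC(=O)c2c(C)cc(OC)c(C)c2O)c(C)c1O
A5 | alternative 3 | methyl 4-(but-2-ynoyloxy)-2-hydroxy-3,5,6-trimethylbenzoate | COC(=O)c1c(C)c(C)c(OC(=O)C#CC)c(C)c1O
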